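**Retrosynthetic overview**
- Last bond: the aryl C6–CH2 bond of the resorcylate ring, made by ester-directed ortho C–H alkylation of a 2,4-bis(MOM-oxy)benzoate with TBS-protected (R)-undec-10-en-4-ol. The ester is installed while the acid still has only one ortho substituent.
- Aryl–alkyl bond of the alcohol half: B-alkyl Suzuki coupling of the alkenyl benzoate with 1-iodo-3,5-bis(MOM-oxy)benzene, which comes from Ir-catalysed C–H borylation of resorcinol bis-MOM ether.
- Ester: Steglich coupling of (R)-undec-10-en-4-ol with 2,4-bis(MOM-oxy)benzoic acid (retention).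
- Both stereocentres come from one building block, (R)-2-propyloxirane opened by hex-5-enylmagnesium bromide.
- No rings are formed; both benzene rings come intact from resorcinol.

Assumption: both stereocentres of the target are (R) (read from the SMILES), and (R)-2-propyloxirane is bought as the single enantiomer.

**Route**

Step 1
Reactants: 1 resorcinol
Product: 2 1,3-bis(methoxymethoxy)benzene
Conditions: MOMCl (2.6 equiv), i-Pr2NEt, CH2Cl2, 0 °C to rt
Reagents that add atoms: chloromethyl methyl ether (MOMCl), COCCl
Why: Williamson-type O-alkylation of both phenols; MOM ethers survive the bases, organometallics and Pd/Ir/Ru steps and come off with acid at the end.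

Step 2
Reactants: 2 1,3-bis(methoxymethoxy)benzene
Product: 3 2-[3,5-bis(methoxymethoxy)phenyl]-4,4,5,5-tetramethyl-1,3,2-dioxaborolane
Conditions: [Ir(OMe)(cod)]2 (1 mol%), dtbpy (2 mol%), B2pin2 (0.75 equiv), THF, 80 °C
Reagents that add atoms: bis(pinacolato)diboron, CC1(C)OB(OC1(C)C)B1OC(C)(C)C(C)(C)O1
Why: Ir-catalysed C–H borylation is sterically controlled, and C5–H is the only C–H of the 1,3-disubstituted ring with no ortho substituent.

Step 3
Reactants: 3 arylboronate
Product: 4 1-iodo-3,5-bis(methoxymethoxy)benzene
Conditions: CuI (10 mol%), 1,10-phenanthroline (20 mol%), KI (1.5 equiv), MeOH/H2O 4:1, air, 80 °C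
Reagents that add atoms: potassium iodide, [K+].[I-]
Why: Cu-catalysed ipso-iododeboronation goes through aryl–Cu transmetalation, so it is ipso-specific and does not iodinate the activated C–H positions; conditions are near-neutral for the MOM groups.

Step 4
Reactants: 2 1,3-bis(methoxymethoxy)benzene
Product: 5 1-bromo-2,4-bis(methoxymethoxy)benzene
Conditions: NBS (1.0 equiv), MeCN, 0 °C to rt
Reagents that add atoms: N-bromosuccinimide, O=C1CCC(=O)N1Br
Why: electrophilic aromatic bromination goes para to one OMOM and ortho to the other (C4), the normal outcome for resorcinol diethers; C2 between the two ethers is more hindered.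

Step 5
Reactants: 5 aryl bromide
Product: 6 2,4-bis(methoxymethoxy)benzoic acid
Conditions: n-BuLi (1.05 equiv), THF, −78 °C; CO2 (g); aq. citric acid to pH 4 at 0 °C
Reagents that add atoms: carbon dioxide, O=C=O
Why: Br/Li exchange at −78 °C is faster than directed lithiation at C2, and the aryllithium is carboxylated; the mild acidic work-up keeps the MOM ethers.

Step 6
Reactants: 7 6-bromohex-1-ene; 8 (R)-2-propyloxirane
Product: 9 (R)-undec-10-en-4-ol
Conditions: 7, Mg, THF (gives hex-5-enylmagnesium bromide, 1.3 equiv); CuI (10 mol%), 8, THF, −40 to 0 °C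
Reagents that add atoms: none
Why: Cu-catalysed Grignard opening of a terminal epoxide occurs at the CH2 carbon (SN2), so the stereocentre of 8 is untouched and is carried over as (R).

Step 7
Reactants: 9 (R)-undec-10-en-4-ol
Product: 10 (R)-tert-butyldimethyl(undec-10-en-4-yloxy)silane
Conditions: TBSCl (1.2 equiv), imidazole, DMF, rt
Reagents that add atoms: tert-butyldimethylsilyl chloride, CC(C)(C)[Si](C)(C)Cl
Why: standard silylation of a secondary alcohol; the TBS ether stops alcohol oxidation or coordination in the Ru step and is removed with the MOM groups.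

Step 8
Reactants: 9 (R)-undec-10-en-4-ol; 6 2,4-bis(methoxymethoxy)benzoic acid
Product: 11 (R)-undec-10-en-4-yl 2,4-bis(methoxymethoxy)benzoate
Conditions: EDC·HCl (1.5 equiv), DMAP (0.5 equiv), CH2Cl2, 0 °C to rt
Reagents that add atoms: none
Why: Steglich esterification works here because the acid has only one ortho substituent; the carbinol C–O bond is not broken, so (R) is retained.

Step 9
Reactants: 11 alkenyl benzoate; 4 1-iodo-3,5-bis(methoxymethoxy)benzene
Product: 12 (R)-11-[3,5-bis(methoxymethoxy)phenyl]undecan-4-yl 2,4-bis(methoxymethoxy)benzoate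
Conditions: 9-BBN (1.3 equiv), THF, 0 °C to rt; then 4, PdCl2(dppf) (5 mol%), aq. K3PO4 (3 equiv), DMF, 50 °C
Reagents that add atoms: none
Why: anti-Markovnikov hydroboration followed by B-alkyl Suzuki–Miyaura sp3–sp2 coupling; 9-BBN does not reduce the benzoate at rt and K3PO4 does not hydrolyse the secondary ester.

Step 10
Reactants: 12 benzoate ester; 10 TBS-protected alkene (3 equiv)
Product: 13 (R)-11-[3,5-bis(methoxymethoxy)phenyl]undecan-4-yl 2,4-bis(methoxymethoxy)-6-[(8R)-8-(tert-butyldimethylsilyloxy)undecyl]benzoate
Conditions: [RuCl2(p-cymene)]2 (5 mol%), AgSbF6 (20 mol%), MesCO2K (30 mol%), PhCl, 4 Å MS, 110 °C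
Reagents that add atoms: none
Why: Proposed new method: ester-carbonyl-directed, carboxylate-assisted cationic Ru(II) anti-Markovnikov hydroarylation of an unactivated 1-alkene. The ester C=O (made more Lewis basic by the 2- and 4-alkoxy donors) binds [Ru(p-cymene)(O2CMes)]+; concerted metalation–deprotonation cleaves the only ortho C–H (C6, meta to both OMOM groups); the alkene inserts into Ru–aryl with the aryl going to the terminal CH2; MesCO2H protonates the Ru–alkyl to release the linear product and regenerate the catalyst (redox-neutral, no new stereocentre, both (R) centres remote). The closest known reactions are Murai-type carbonyl-directed ortho-alkylation (ketones; esters only when electron-poor and with vinylsilanes), cationic Ru(II)/carboxylate ester-directed oxidative ortho-alkenylation with acrylates, and pyridine-directed Ru(II)-carboxylate hydroarylation of unactivated alkenes.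

Step 11
Reactants: 13 protected integracin B
Product: 14 integracin B, (R)-11-(3,5-dihydroxyphenyl)undecan-4-yl 2,4-dihydroxy-6-[(R)-8-hydroxyundecyl]benzoate
Conditions: 3 M HCl in MeOH, THF co-solvent, 40 °C
Reagents that add atoms: none
Why: acid solvolysis removes the four MOM acetals and the TBS ether in one operation; the di-ortho-substituted secondary benzoate resists acid methanolysis and neither carbinol centre can ionise, so both stay (R).

**Compound list**
1 | resorcinol (benzene-1,3-diol) | Oc1cccc(O)c1 | starting material
2 | 1,3-bis(methoxymethoxy)benzene | COCOc1cccc(OCOC)c1 | intermediate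
3 | 2-[3,5-bis(methoxymethoxy)phenyl]-4,4,5,5-tetramethyl-1,3,2-dioxaborolane | COCOc1cc(OCOC)cc(B2OC(C)(C)C(C)(C)O2)c1 | intermediate
4 | 1-iodo-3,5-bis(methoxymethoxy)benzene | COCOc1cc(I)cc(OCOC)c1 | intermediate
5 | 1-bromo-2,4-bis(methoxymethoxy)benzene | COCOc1ccc(Br)c(OCOC)c1 | intermediate
6 | 2,4-bis(methoxymethoxy)benzoic acid | COCOc1ccc(C(=O)O)c(OCOC)c1 | intermediate
7 | 6-bromohex-1-ene | C=CCCCCBr | starting material
8 | (R)-2-propyloxirane | CCC[C@@H]1CO1 | starting material
9 | (R)-undec-10-en-4-ol | CCC[C@@H](O)CCCCCC=C | intermediate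
10 | (R)-tert-butyldimethyl(undec-10-en-4-yloxy)silane | CCC[C@@H](O[Si](C)(C)C(C)(C)C)CCCCCC=C | intermediate
11 | (R)-undec-10-en-4-yl 2,4-bis(methoxymethoxy)benzoate | COCOc1ccc(C(=O)O[C@H](CCC)CCCCCC=C)c(OCOC)c1 | intermediate
12 | (R)-11-[3,5-bis(methoxymethoxy)phenyl]undecan-4-yl 2,4-bis(methoxymethoxy)benzoate | COCOc1ccc(C(=O)O[C@H](CCC)CCCCCCCc2cc(OCOC)cc(OCOC)c2)c(OCOC)c1 | intermediate
13 | (R)-11-[3,5-bis(methoxymethoxy)phenyl]undecan-4-yl 2,4-bis(methoxymethoxy)-6-[(8R)-8-(tert-butyldimethylsilyloxy)undecyl]benzoate | CCC[C@@H](O[Si](C)(C)C(C)(C)C)CCCCCCCc1cc(OCOC)cc(OCOC)c1C(=O)O[C@H](CCC)CCCCCCCc1cc(OCOC)cc(OCOC)c1 | intermediate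
14 | integracin B | CCC[C@@H](O)CCCCCCCc1cc(O)cc(O)c1C(=O)O[C@H](CCC)CCCCCCCc1cc(O)cc(O)c1 | target

**Totals**
Total step count: 11.
Longest linear sequence: 7 steps (1, 4, 5, 8, 9, 10, 11).

**Steps most likely to fail**
1. Step 10 (proposed new step). Risks: the ester may direct too weakly, the alkene may isomerise, and β-hydride elimination may give alkenyl or allyl arenes. Fallback (known chemistry): build the hindered acid conventionally and esterify by Mitsunobu inversion.
   - B-alkyl Suzuki coupling of the 9-BBN adduct of 10 with 4 gives the 5-alkylresorcinol bis-MOM ether.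
   - NBS bromination ortho to the chain, then Br/Li exchange and CO2, gives the 2,4-bis(MOM-oxy)-6-alkylbenzoic acid.
   - Mitsunobu esterification (PPh3, DIAD) with (S)-11-[3,5-bis(methoxymethoxy)phenyl]undecan-4-ol, made the same way from (S)-2-propyloxirane, gives 13 with inversion; then step 11.
2. Step 3 (iododeboronation of an electron-rich arylboronate). Risks: protodeboronation or phenol/aryl ether formation. Fallback: start from 3-bromophenol (MOM ether, Ir-catalysed C–H borylation then oxidation to the phenol, second MOM) to reach 1-bromo-3,5-bis(methoxymethoxy)benzene, and use it in step 9.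
3. Step 11 (global acid deprotection). Risk: formaldehyde released from four MOM groups can alkylate the free resorcinol rings. Fallback: carry the phenols as TIPS ethers from step 1 (the benzoic acid is then made by Kolbe–Schmitt carboxylation of resorcinol and silylation) and finish with one fluoride desilylation (HF·pyridine or TBAF/AcOH).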